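A small charge of substrate dripping into partner reacts, I assume, at a rate proportional to [substrate][partner]. The rate per substrate, k′ = k[partner], is then pseudo-first-order, and its fall shows [partner] fading.

| flask | substrate | partner | protic impurity | temperature | remark | time |
|---|---|---|---|---|---|---|
| south-east | 0.50 M (fed, over 1.5 min) | 2 equiv | 0.11 M | −15 °C | run made earlier |  |
| east | 0.50 M (fed, over 1.5 min) | 2 equiv | 0.18 M | 5 °C | run made earlier |  |
| elm | 0.50 M (fed, over 1.5 min) | 2.00 equiv | 0.250 M |  | at −10 °C until 1.5 min, from then on at 20 °C | 12 min |
| birch | 0.50 M (fed, over 5.0 min) | 2.00 equiv | 0.120 M |  | at 20 °C throughout | 12 min |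

| run | time / min | target / % | substrate / % |
|---|---|---|---|
| south-east | 1.33 | 0 | 81.3 |
| south-east | 3.00 | 2.0 | 75.4 |
| south-east | 4.00 | 1.3 | 68.2 |
| south-east | 6.00 | 5.9 | 59.1 |
| south-east | 8.00 | 8.2 | 53.0 |
| east | 0.667 | 0 | 38.5 |
| east | 1.33 | 2.7 | 75.2 |
| east | 2.00 | 6.3 | 82.6 |
| east | 3.00 | 9.9 | 81.7 |
| east | 4.00 | 13.0 | 81.8 |

(each reading ± 0.5 percentage points)

* which one finishes higher in amount of target, in percent of the substrate charged ("neither" within 2 percentage points) (elm / birch / neither)
* amount of target at the end, in percent of the substrate charged, elm
* amount of target at the end, in percent of the substrate charged, birch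

In the south-east run, after the feed, k′ falls from 0.100 /min to 0.0545 /min, which reads as a lifetime of 5.73 min at −15 °C. In the east run I take the substrate lost as fed minus found, and k′ falls from 0.199 /min to 0.0744 /min, a lifetime of 0.678 min at 5 °C. Both are rough readings, and the differing impurity is folded into them.

Assuming the same factor per degree, the partner lifetime, the time in which [partner] falls by a factor e at a given temperature, is 0.137 min at 20 °C and 3.36 min at −10 °C.

The ladder then runs upward from that 0.137 min, through the short feed of 1.5 min and the cold lifetime, to the long feed of 5.0 min and the 12 min allowed. On the lowest rung stands birch, whose partner lifetime is shorter than its feed. Substrate enters at a steady rate, so what meets living partner in birch is what comes in during about one lifetime, a short stretch of the feed. Elm's feed is shorter than its cold lifetime, so I reckon its substrate is in with 64.0% of the partner still alive when it warms. On the top rung, target lags: in the east run it climbs from 6.3% to 13.0% while substrate stands flat. I therefore put elm above the 18.2% that the east run converted, and well above birch.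

The forecast says birch, with 33% for elm and 40% for birch, reasoning that “Elm has much more impurity, which probably costs more than its quicker feed gains”. There I differ.

The flask gives elm: elm ends at 27.3%, birch at 0.878%.

    substrate + partner → intermediate + released group (k = 0.00440 /M/s, Ea = 49.0 kJ/mol)
    intermediate → target (k = 0.00140 /s, Ea = 71.0 kJ/mol)
    partner + protic impurity → quenched reagent (k = 0.00510 /M/s, Ea = 40.0 kJ/mol)
    partner → decomposed reagent (k = 0.00320 /s, Ea = 77.0 kJ/mol)
    partner + target → over-reaction product (k = 0.00330 /M/s, Ea = 60.0 kJ/mol)
    (constants at −10 °C)

Bit-by-bit addition is a part of the reason: birch with its substrate in at once reaches 25.6% instead of 0.878%. As dosed, birch has 0.137 min of partner lifetime against 5.0 min of feed, and it converts 0.901% of its substrate, with 0% of partner at the end of the feed. The same flask at −5 °C has a reckoned lifetime of 1.97 min against that feed, and it ends at 17.4% of target.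

The numbers in the tables are calculated for an exercise; scatter was added.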